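**Plan**

1. Target: (3R)‑3‑[(2S,3R)‑5‑hydroxy‑7‑methoxy‑2,3‑dimethyl‑8‑(3‑methylbut‑2‑enyl)‑4‑oxochroman‑6‑yl]octanoic acid. The enabling feature is its fully substituted benzene ring (C4a, C5, C6, C7, C8, C8a) with oxygen on C5, C7 and C8a, the positions that a ketene carbonyl, a ynol ether and a cyclic enol ether occupy after a vinylketene–alkyne benzannulation.
2. Retrosynthesis: the acid goes back to a primary alcohol, the C4 ketone to a silylated carbinol and the 7‑methyl ether to a phenol. The benzene ring is then cut at C5–C6, C7–C8 and C4a–C5 (C8–C8a arises by a Wolff shift), giving a 6‑(α‑diazoacyl)dihydropyran and a chiral siloxyalkyne. The dihydropyran is cut at O1–C8a and C2–C3 (hetero‑Diels–Alder), the alkyne at the bond between the stereocentre and its CH2 arm (enolate allylation).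
3. Forward: the dihydropyran ring is built first, acylated at C6 and diazotised; the alkyne is made in a second branch; the benzene ring is then annulated onto the pyran in one operation, and five steps set the final oxidation levels.
4. Stereochemistry: C2 and C3 (2S,3R, cis) come from a catalyst‑controlled endo hetero‑Diels–Alder reaction. The side‑chain centre (R) comes from an Evans allylation and passes through the ynolate 1,2‑shift with retention. C3 is protected by keeping C4 as a carbinol until only neutral or weakly acidic steps remain.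
5. The side‑chain carboxyl travels as a TIPS‑protected primary alcohol because an ester would not survive ynolate generation. All silyl groups are TIPS so that tert‑butyllithium can be used and one fluoride treatment removes them together.

Key step: step 15

Assumption: the chromium catalyst of the (1R,2S)‑aminoindanol series is taken to deliver the diene to the Re face of acetaldehyde; if the sense is the opposite, its mirror image is used and nothing else changes.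

**Route**

Step 1
Reactants: 1 (E)‑4‑methoxybut‑3‑en‑2‑one
Product: 3 (E)‑1‑methoxypent‑1‑en‑3‑one, via lithium dienolate 2 (not isolated)
Conditions: LiN(i‑Pr)2, THF, −78 °C; then MeI, −78 → −20 °C
Reagents that add atoms: iodomethane, CI
Why: Kinetic α′‑deprotonation of the vinylogous ester gives the cross‑conjugated lithium dienolate, and its C‑methylation (enolate alkylation of the Stork–Danheiser type) installs the carbon that ends as the C3 methyl group.

Step 2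
Reactants: 3 (E)‑1‑methoxypent‑1‑en‑3‑one
Product: 4 (1E,3Z)‑1‑methoxy‑3‑(triethylsilyloxy)penta‑1,3‑diene
Conditions: TESOTf, Et3N, Et2O, 0 °C
Reagents that add atoms: triethylsilyl trifluoromethanesulfonate, CC[Si](CC)(CC)OS(=O)(=O)C(F)(F)F
Why: Soft enolisation with a silyl triflate and triethylamine (silyl enol ether formation) gives the (Z)‑enol ether, which places the terminal methyl on the outside of the s‑cis 1‑methoxy‑3‑silyloxy diene.

Step 3
Reactants: 4 (1E,3Z)‑1‑methoxy‑3‑(triethylsilyloxy)penta‑1,3‑diene; 5 acetaldehyde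
Product: 7 (2S,3R)‑2,3‑dimethyl‑2,3‑dihydro‑4H‑pyran‑4‑one, via cycloadduct 6 (not isolated)
Conditions: [CrCl(L)] (3 mol %; L = dianion of (1R,2S)‑1‑{[3‑(1‑adamantyl)‑2‑hydroxy‑5‑methylbenzylidene]amino}indan‑2‑ol; trivalent chromium), 4 Å molecular sieves, neat, 0 °C; then CF3CO2H (cat.), CH2Cl2, 0 °C
Reagents that add atoms: none
Why: Catalytic asymmetric hetero‑Diels–Alder reaction in which the chiral chromium Lewis acid delivers the diene to the Re face of bound acetaldehyde (C2 becomes S) and the endo transition state puts the aldehyde methyl cis to the outside diene methyl (C3 becomes R), after which acid eliminates methanol and unmasks the enone.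

Step 4
Reactants: 7 (2S,3R)‑2,3‑dimethyl‑2,3‑dihydro‑4H‑pyran‑4‑one
Product: 8 (2S,3S,4S)‑2,3‑dimethyl‑3,4‑dihydro‑2H‑pyran‑4‑ol
Conditions: NaBH4, CeCl3·7H2O, MeOH, −78 → −40 °C
Reagents that add atoms: none
Why: Luche reduction gives selective 1,2‑reduction of the vinylogous ester carbonyl, hydride arriving anti to the pseudo‑axial C3 methyl so that the all‑cis alcohol is expected, a centre that is erased again in step 17.

Step 5
Reactants: 8 (2S,3S,4S)‑2,3‑dimethyl‑3,4‑dihydro‑2H‑pyran‑4‑ol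
Product: 9 (2S,3R,4S)‑2,3‑dimethyl‑4‑(triisopropylsilyloxy)‑3,4‑dihydro‑2H‑pyran
Conditions: TIPSOTf, 2,6‑lutidine, CH2Cl2, −78 → 0 °C
Reagents that add atoms: triisopropylsilyl trifluoromethanesulfonate, CC(C)[Si](C(C)C)(C(C)C)OS(=O)(=O)C(F)(F)F
Why: Silylation of the secondary allylic alcohol with a silyl triflate and a hindered pyridine base; triisopropylsilyl is chosen because it carries no Si–CH3 group that tert‑butyllithium could metalate in step 7.

Step 6
Reactants: 10 5‑methylhex‑4‑enoic acid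
Product: 12 N‑methoxy‑N,5‑dimethylhex‑4‑enamide, via acyl imidazole 11 (not isolated)
Conditions: 1,1'‑carbonyldiimidazole, CH2Cl2, 0 °C → rt; then MeNHOMe·HCl, rt
Reagents that add atoms: N,O‑dimethylhydroxylamine hydrochloride, CNOC.Cl
Why: Acyl imidazole activation followed by aminolysis (amide coupling) gives the N‑methoxy‑N‑methylamide, an acyl donor that stops at the ketone stage with organolithiums.

Step 7
Reactants: 9 (2S,3R,4S)‑2,3‑dimethyl‑4‑(triisopropylsilyloxy)‑3,4‑dihydro‑2H‑pyran; 12 N‑methoxy‑N,5‑dimethylhex‑4‑enamide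
Product: 14 1‑[(2S,3R,4R)‑2,3‑dimethyl‑4‑(triisopropylsilyloxy)‑3,4‑dihydro‑2H‑pyran‑6‑yl]‑5‑methylhex‑4‑en‑1‑one, via 6‑lithio dihydropyran 13 (not isolated)
Conditions: t‑BuLi, THF, −78 → 0 °C; then 12, −78 → 0 °C
Reagents that add atoms: none
Why: Vinylic α‑lithiation of the cyclic enol ether at C6, as in C1‑lithiation of silylated glycals, followed by acylation through the chelated tetrahedral adduct of the N‑methoxy‑N‑methylamide gives the ketone without over‑addition.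

Step 8
Reactants: 14 1‑[(2S,3R,4R)‑2,3‑dimethyl‑4‑(triisopropylsilyloxy)‑3,4‑dihydro‑2H‑pyran‑6‑yl]‑5‑methylhex‑4‑en‑1‑one
Product: 17 2‑diazo‑1‑[(2S,3R,4R)‑2,3‑dimethyl‑4‑(triisopropylsilyloxy)‑3,4‑dihydro‑2H‑pyran‑6‑yl]‑5‑methylhex‑4‑en‑1‑one, via lithium enolate 15 (not isolated), via trifluoroacetyl diketone 16 (not isolated)
Conditions: LiN(SiMe3)2, THF, −78 °C; CF3CO2CH2CF3, −78 °C; then MsN3, Et3N, H2O, MeCN, rt
Reagents that add atoms: methanesulfonyl azide, CS(=O)(=O)N=[N+]=[N-]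
Why: Deacylative (detrifluoroacetylative) Regitz diazo transfer: the single enolisable position is trifluoroacetylated and the activated 1,3‑diketone accepts the diazo group from the sulfonyl azide with loss of the trifluoroacetyl group, under conditions that spare the enol ether and the silyl ether.

Step 9
Reactants: 18 (S)‑4‑benzyloxazolidin‑2‑one; 19 heptanoyl chloride
Product: 20 (S)‑4‑benzyl‑3‑heptanoyloxazolidin‑2‑one
Conditions: Et3N, DMAP (cat.), CH2Cl2, 0 °C → rt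
Reagents that add atoms: none
Why: N‑Acylation of the oxazolidinone by the acid chloride under nucleophilic catalysis gives the imide for auxiliary‑controlled alkylation.

Step 10
Reactants: 20 (S)‑4‑benzyl‑3‑heptanoyloxazolidin‑2‑one
Product: 22 (S)‑4‑benzyl‑3‑[(2R)‑2‑allylheptanoyl]oxazolidin‑2‑one, via sodium enolate 21 (not isolated)
Conditions: NaN(SiMe3)2, THF, −78 °C; then allyl iodide, −78 → −45 °C
Reagents that add atoms: allyl iodide, C=CCI
Why: Evans alkylation in which the chelated (Z)‑sodium enolate is allylated on the face opposite the benzyl group, which sets the side‑chain stereocentre as R.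

Step 11
Reactants: 22 (S)‑4‑benzyl‑3‑[(2R)‑2‑allylheptanoyl]oxazolidin‑2‑one
Product: 23 ethyl (2R)‑2‑allylheptanoate
Conditions: Ti(OEt)4 (cat.), EtOH, reflux
Reagents that add atoms: ethanol, CCO
Why: Titanate‑mediated transesterification attacks the exocyclic imide carbonyl under near‑neutral conditions, giving the ethyl ester without epimerising the α‑centre and releasing the auxiliary.

Step 12
Reactants: 23 ethyl (2R)‑2‑allylheptanoate
Product: 25 ethyl (2R)‑2‑(2‑hydroxyethyl)heptanoate, via aldehyde 24 (not isolated)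
Conditions: O3, CH2Cl2/MeOH, −78 °C; then NaBH4, −78 → 0 °C
Reagents that add atoms: ozone, [O-][O+]=O
Why: Ozonolysis of the terminal alkene with reductive work‑up by borohydride shortens the allyl group to a 2‑hydroxyethyl group while the ethyl ester survives at low temperature; the hydroxy ester is silylated at once to forestall lactonisation.

Step 13
Reactants: 25 ethyl (2R)‑2‑(2‑hydroxyethyl)heptanoate
Product: 26 ethyl (2R)‑2‑[2‑(triisopropylsilyloxy)ethyl]heptanoate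
Conditions: TIPSCl, imidazole, DMF, 0 °C → rt
Reagents that add atoms: chlorotriisopropylsilane, CC(C)[Si](Cl)(C(C)C)C(C)C
Why: Silylation of the primary alcohol gives a TIPS ether that is inert to the lithium amides and butyllithium of step 14, which an ester or free acid in this position would not be.

Step 14
Reactants: 26 ethyl (2R)‑2‑[2‑(triisopropylsilyloxy)ethyl]heptanoate
Product: 29 (3R)‑3‑pentyl‑1,5‑bis(triisopropylsilyloxy)pent‑1‑yne, via dibromo enolate 27 (not isolated), via lithium ynolate 28 (not isolated)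
Conditions: CH2Br2, lithium 2,2,6,6‑tetramethylpiperidide, THF, −78 °C; LiN(SiMe3)2, −78 °C; n‑BuLi, −78 °C → rt; then TIPSCl, −78 °C → rt
Reagents that add atoms: dibromomethane, BrCBr; chlorotriisopropylsilane, CC(C)[Si](Cl)(C(C)C)C(C)C
Why: Kowalski ynolate synthesis: dibromomethyllithium adds to the ester, the dibromo enolate undergoes bromine–lithium exchange and a 1,2‑alkyl shift with retention at the migrating stereocentre, and the lithium ynolate is O‑silylated by the bulky chlorosilane.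

Step 15
Reactants: 17 2‑diazo‑1‑[(2S,3R,4R)‑2,3‑dimethyl‑4‑(triisopropylsilyloxy)‑3,4‑dihydro‑2H‑pyran‑6‑yl]‑5‑methylhex‑4‑en‑1‑one; 29 (3R)‑3‑pentyl‑1,5‑bis(triisopropylsilyloxy)pent‑1‑yne
Product: 32 (2S,3R,4R)‑2,3‑dimethyl‑8‑(3‑methylbut‑2‑enyl)‑6‑[(3R)‑1‑(triisopropylsilyloxy)octan‑3‑yl]‑4,7‑bis(triisopropylsilyloxy)chroman‑5‑ol, via vinylketene 30 (not isolated), via vinylcyclobutenone 31 (not isolated)
Conditions: hν (254 nm, quartz), ClCH2CH2Cl, rt; then 80 °C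
Reagents that add atoms: none
Why: Irradiation expels N2 and the dihydropyranyl group migrates from the carbonyl carbon to the diazo carbon (Wolff rearrangement, which makes C8–C8a) to give vinylketene 30, whose C=C bond adds to the siloxyalkyne in a [2+2] cycloaddition (C5–C6 and C7–C8) to give the 4‑vinylcyclobutenone 31, and heating opens this by four‑electron electrocyclic cleavage to a dienylketene. The benzene ring, the only ring formed, is closed by thermal six‑electron electrocyclisation of that dienylketene onto pyran C5 (C4a–C5), and tautomerisation of the cyclohexadienone gives the phenol. The closest known reaction is the Danheiser benzannulation in its photochemical Wolff variant, in which α‑diazo enones and siloxyalkynes give resorcinol monosilyl ethers. No stereocentre is created, the four existing ones lie outside the reacting atoms, and C3 cannot enolise because C4 is a silyl ether during the step. The regiochemistry needed (side chain on C6, siloxy group on C7) is secured by the polarisation of the ynol ether, whose nucleophilic β‑carbon bonds to the ketene carbonyl carbon. The chemoselectivity needed is Wolff shift over 1,2‑hydrogen shift from the prenyl CH2, which is favoured by photochemical (not metal‑catalysed) activation and by the high migratory aptitude of the electron‑rich alkenyl group.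

Step 16
Reactants: 32 (2S,3R,4R)‑2,3‑dimethyl‑8‑(3‑methylbut‑2‑enyl)‑6‑[(3R)‑1‑(triisopropylsilyloxy)octan‑3‑yl]‑4,7‑bis(triisopropylsilyloxy)chroman‑5‑ol
Product: 33 (2S,3S,4R)‑6‑[(3R)‑1‑hydroxyoctan‑3‑yl]‑2,3‑dimethyl‑8‑(3‑methylbut‑2‑enyl)chromane‑4,5,7‑triol
Conditions: Bu4NF, THF, 0 °C → rt; aq NH4Cl; used crude
Reagents that add atoms: none
Why: Fluoride‑mediated desilylation removes the aryl, primary and secondary TIPS ethers in one operation under non‑acidic conditions, so the easily ionised benzylic alcohol is not exposed to acid and is carried on crude.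

Step 17
Reactants: 33 (2S,3S,4R)‑6‑[(3R)‑1‑hydroxyoctan‑3‑yl]‑2,3‑dimethyl‑8‑(3‑methylbut‑2‑enyl)chromane‑4,5,7‑triol
Product: 34 (2S,3R)‑5,7‑dihydroxy‑6‑[(3R)‑1‑hydroxyoctan‑3‑yl]‑2,3‑dimethyl‑8‑(3‑methylbut‑2‑enyl)chroman‑4‑one
Conditions: MnO2 (activated), EtOAc, rt
Reagents that add atoms: none
Why: Benzylic oxidation with activated MnO2 converts only the C4 carbinol (the primary aliphatic alcohol is inert) into the ketone, which is held by a hydrogen bond from the 5‑hydroxyl, under neutral conditions that keep the cis C3 centre.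

Step 18
Reactants: 34 (2S,3R)‑5,7‑dihydroxy‑6‑[(3R)‑1‑hydroxyoctan‑3‑yl]‑2,3‑dimethyl‑8‑(3‑methylbut‑2‑enyl)chroman‑4‑one
Product: 35 (2S,3R)‑5‑hydroxy‑6‑[(3R)‑1‑hydroxyoctan‑3‑yl]‑7‑methoxy‑2,3‑dimethyl‑8‑(3‑methylbut‑2‑enyl)chroman‑4‑one
Conditions: CH2N2, Et2O/MeOH, 0 °C
Reagents that add atoms: diazomethane, C=[N+]=[N-]
Why: Diazomethane O‑methylation is selective for the more acidic, non‑chelated 7‑hydroxyl, because the 5‑hydroxyl is hydrogen‑bonded to the C4 carbonyl and aliphatic alcohols do not react, and its neutrality protects C3.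

Step 19
Reactants: 35 (2S,3R)‑5‑hydroxy‑6‑[(3R)‑1‑hydroxyoctan‑3‑yl]‑7‑methoxy‑2,3‑dimethyl‑8‑(3‑methylbut‑2‑enyl)chroman‑4‑one
Product: 36 (3R)‑3‑[(2S,3R)‑5‑hydroxy‑7‑methoxy‑2,3‑dimethyl‑8‑(3‑methylbut‑2‑enyl)‑4‑oxochroman‑6‑yl]octanal
Conditions: Dess–Martin periodinane (1.1 equiv), NaHCO3, CH2Cl2, 0 °C
Reagents that add atoms: none
Why: Dess–Martin oxidation of the primary alcohol under bicarbonate buffering gives the aldehyde without touching the chelated phenol, the prenyl group or the epimerisable C3 centre, the oxidant being limited so that the lactol form is not taken on to a lactone.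

Step 20
Reactants: 36 (3R)‑3‑[(2S,3R)‑5‑hydroxy‑7‑methoxy‑2,3‑dimethyl‑8‑(3‑methylbut‑2‑enyl)‑4‑oxochroman‑6‑yl]octanal
Product: 37 (3R)‑3‑[(2S,3R)‑5‑hydroxy‑7‑methoxy‑2,3‑dimethyl‑8‑(3‑methylbut‑2‑enyl)‑4‑oxochroman‑6‑yl]octanoic acid
Conditions: NaClO2, NaH2PO4, 2‑methyl‑2‑butene, t‑BuOH/H2O, 0 °C → rt
Reagents that add atoms: sodium chlorite, [Na+].[O-]Cl=O
Why: Pinnick oxidation converts the aldehyde (or its lactol) into the carboxylic acid at about pH 4, with excess 2‑methyl‑2‑butene scavenging hypochlorous acid so that the prenyl group and the arene are spared.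

**Compound list**

1 | (E)‑4‑methoxybut‑3‑en‑2‑one | CO/C=C/C(C)=O | starting material
2 | lithium (E)‑4‑methoxybuta‑1,3‑dien‑2‑olate (not isolated) | CO/C=C/C(=C)O[Li] | intermediate
3 | (E)‑1‑methoxypent‑1‑en‑3‑one | CO/C=C/C(=O)CC | intermediate
4 | (1E,3Z)‑1‑methoxy‑3‑(triethylsilyloxy)penta‑1,3‑diene | CO/C=C/C(O[Si](CC)(CC)CC)=C/C | intermediate
5 | acetaldehyde | CC=O | starting material
6 | (2S,5R,6S)‑2‑methoxy‑5,6‑dimethyl‑4‑(triethylsilyloxy)‑5,6‑dihydro‑2H‑pyran, all‑cis cycloadduct (not isolated) | CO[C@H]1O[C@@H](C)[C@@H](C)C(O[Si](CC)(CC)CC)=C1 | intermediate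
7 | (2S,3R)‑2,3‑dimethyl‑2,3‑dihydro‑4H‑pyran‑4‑one | O1[C@@H](C)[C@@H](C)C(=O)C=C1 | intermediate
8 | (2S,3S,4S)‑2,3‑dimethyl‑3,4‑dihydro‑2H‑pyran‑4‑ol (all‑cis) | O1[C@@H](C)[C@@H](C)[C@@H](O)C=C1 | intermediate
9 | (2S,3R,4S)‑2,3‑dimethyl‑4‑(triisopropylsilyloxy)‑3,4‑dihydro‑2H‑pyran (all‑cis) | O1[C@@H](C)[C@@H](C)[C@@H](O[Si](C(C)C)(C(C)C)C(C)C)C=C1 | intermediate
10 | 5‑methylhex‑4‑enoic acid | CC(C)=CCCC(=O)O | starting material
11 | 1‑(imidazol‑1‑yl)‑5‑methylhex‑4‑en‑1‑one (not isolated) | CC(C)=CCCC(=O)n1ccnc1 | intermediate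
12 | N‑methoxy‑N,5‑dimethylhex‑4‑enamide | CC(C)=CCCC(=O)N(C)OC | intermediate
13 | [(2S,3R,4R)‑2,3‑dimethyl‑4‑(triisopropylsilyloxy)‑3,4‑dihydro‑2H‑pyran‑6‑yl]lithium (not isolated) | O1[C@@H](C)[C@@H](C)[C@@H](O[Si](C(C)C)(C(C)C)C(C)C)C=C1[Li] | intermediate
14 | 1‑[(2S,3R,4R)‑2,3‑dimethyl‑4‑(triisopropylsilyloxy)‑3,4‑dihydro‑2H‑pyran‑6‑yl]‑5‑methylhex‑4‑en‑1‑one | O1[C@@H](C)[C@@H](C)[C@@H](O[Si](C(C)C)(C(C)C)C(C)C)C=C1C(=O)CCC=C(C)C | intermediate
15 | lithium enolate of 14, enolised toward C2 of the hexenone chain (not isolated) | O1[C@@H](C)[C@@H](C)[C@@H](O[Si](C(C)C)(C(C)C)C(C)C)C=C1C(O[Li])=CCC=C(C)C | intermediate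
16 | 1‑[(2S,3R,4R)‑2,3‑dimethyl‑4‑(triisopropylsilyloxy)‑3,4‑dihydro‑2H‑pyran‑6‑yl]‑5‑methyl‑2‑(trifluoroacetyl)hex‑4‑en‑1‑one, C2 epimers (not isolated) | O1[C@@H](C)[C@@H](C)[C@@H](O[Si](C(C)C)(C(C)C)C(C)C)C=C1C(=O)C(CC=C(C)C)C(=O)C(F)(F)F | intermediate
17 | 2‑diazo‑1‑[(2S,3R,4R)‑2,3‑dimethyl‑4‑(triisopropylsilyloxy)‑3,4‑dihydro‑2H‑pyran‑6‑yl]‑5‑methylhex‑4‑en‑1‑one | O1[C@@H](C)[C@@H](C)[C@@H](O[Si](C(C)C)(C(C)C)C(C)C)C=C1C(=O)C(=[N+]=[N-])CC=C(C)C | intermediate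
18 | (S)‑4‑benzyloxazolidin‑2‑one | O=C1N[C@@H](Cc2ccccc2)CO1 | starting material
19 | heptanoyl chloride | CCCCCCC(=O)Cl | starting material
20 | (S)‑4‑benzyl‑3‑heptanoyloxazolidin‑2‑one | CCCCCCC(=O)N1[C@@H](Cc2ccccc2)COC1=O | intermediate
21 | sodium (Z)‑enolate of 20 (not isolated) | CCCCC/C=C(\O[Na])N1[C@@H](Cc2ccccc2)COC1=O | intermediate
22 | (S)‑4‑benzyl‑3‑[(2R)‑2‑allylheptanoyl]oxazolidin‑2‑one | CCCCC[C@H](CC=C)C(=O)N1[C@@H](Cc2ccccc2)COC1=O | intermediate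
23 | ethyl (2R)‑2‑allylheptanoate | CCCCC[C@H](CC=C)C(=O)OCC | intermediate
24 | ethyl (2R)‑2‑(2‑oxoethyl)heptanoate (not isolated) | CCCCC[C@H](CC=O)C(=O)OCC | intermediate
25 | ethyl (2R)‑2‑(2‑hydroxyethyl)heptanoate | CCCCC[C@H](CCO)C(=O)OCC | intermediate
26 | ethyl (2R)‑2‑[2‑(triisopropylsilyloxy)ethyl]heptanoate | CCCCC[C@H](CCO[Si](C(C)C)(C(C)C)C(C)C)C(=O)OCC | intermediate
27 | lithium (3R)‑1,1‑dibromo‑3‑[2‑(triisopropylsilyloxy)ethyl]oct‑1‑en‑2‑olate (not isolated) | CCCCC[C@H](CCO[Si](C(C)C)(C(C)C)C(C)C)C(O[Li])=C(Br)Br | intermediate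
28 | lithium (3R)‑3‑[2‑(triisopropylsilyloxy)ethyl]oct‑1‑yn‑1‑olate (not isolated) | CCCCC[C@H](CCO[Si](C(C)C)(C(C)C)C(C)C)C#CO[Li] | intermediate
29 | (3R)‑3‑pentyl‑1,5‑bis(triisopropylsilyloxy)pent‑1‑yne | CCCCC[C@H](CCO[Si](C(C)C)(C(C)C)C(C)C)C#CO[Si](C(C)C)(C(C)C)C(C)C | intermediate
30 | [(2S,3R,4R)‑2,3‑dimethyl‑4‑(triisopropylsilyloxy)‑3,4‑dihydro‑2H‑pyran‑6‑yl](3‑methylbut‑2‑enyl)ketene (not isolated) | O1[C@@H](C)[C@@H](C)[C@@H](O[Si](C(C)C)(C(C)C)C(C)C)C=C1C(CC=C(C)C)=C=O | intermediate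
31 | 4‑[(2S,3R,4R)‑2,3‑dimethyl‑4‑(triisopropylsilyloxy)‑3,4‑dihydro‑2H‑pyran‑6‑yl]‑4‑(3‑methylbut‑2‑enyl)‑2‑[(3R)‑1‑(triisopropylsilyloxy)octan‑3‑yl]‑3‑(triisopropylsilyloxy)cyclobut‑2‑en‑1‑one, both C4 epimers (not isolated) | O1[C@@H](C)[C@@H](C)[C@@H](O[Si](C(C)C)(C(C)C)C(C)C)C=C1C2(CC=C(C)C)C(=O)C([C@H](CCCCC)CCO[Si](C(C)C)(C(C)C)C(C)C)=C2O[Si](C(C)C)(C(C)C)C(C)C | intermediate
32 | (2S,3R,4R)‑2,3‑dimethyl‑8‑(3‑methylbut‑2‑enyl)‑6‑[(3R)‑1‑(triisopropylsilyloxy)octan‑3‑yl]‑4,7‑bis(triisopropylsilyloxy)chroman‑5‑ol | CCCCC[C@H](CCO[Si](C(C)C)(C(C)C)C(C)C)c1c(O)c2c(c(CC=C(C)C)c1O[Si](C(C)C)(C(C)C)C(C)C)O[C@@H](C)[C@@H](C)[C@H]2O[Si](C(C)C)(C(C)C)C(C)C | intermediate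
33 | (2S,3S,4R)‑6‑[(3R)‑1‑hydroxyoctan‑3‑yl]‑2,3‑dimethyl‑8‑(3‑methylbut‑2‑enyl)chromane‑4,5,7‑triol | CCCCC[C@H](CCO)c1c(O)c2c(c(CC=C(C)C)c1O)O[C@@H](C)[C@@H](C)[C@H]2O | intermediate
34 | (2S,3R)‑5,7‑dihydroxy‑6‑[(3R)‑1‑hydroxyoctan‑3‑yl]‑2,3‑dimethyl‑8‑(3‑methylbut‑2‑enyl)chroman‑4‑one | CCCCC[C@H](CCO)c1c(O)c2c(c(CC=C(C)C)c1O)O[C@@H](C)[C@@H](C)C2=O | intermediate
35 | (2S,3R)‑5‑hydroxy‑6‑[(3R)‑1‑hydroxyoctan‑3‑yl]‑7‑methoxy‑2,3‑dimethyl‑8‑(3‑methylbut‑2‑enyl)chroman‑4‑one | CCCCC[C@H](CCO)c1c(O)c2c(c(CC=C(C)C)c1OC)O[C@@H](C)[C@@H](C)C2=O | intermediate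
36 | (3R)‑3‑[(2S,3R)‑5‑hydroxy‑7‑methoxy‑2,3‑dimethyl‑8‑(3‑methylbut‑2‑enyl)‑4‑oxochroman‑6‑yl]octanal | CCCCC[C@H](CC=O)c1c(O)c2c(c(CC=C(C)C)c1OC)O[C@@H](C)[C@@H](C)C2=O | intermediate
37 | (3R)‑3‑[(2S,3R)‑5‑hydroxy‑7‑methoxy‑2,3‑dimethyl‑8‑(3‑methylbut‑2‑enyl)‑4‑oxochroman‑6‑yl]octanoic acid (CNP0217102.1) | CCCCC[C@H](CC(=O)O)c1c(O)c2c(c(CC=C(C)C)c1OC)O[C@@H](C)[C@@H](C)C2=O | target

**Step count**

Total: 20 steps. Longest linear sequence: 13 steps (steps 1–5, 7, 8, 15–20, from compound 1).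

**Steps most likely to fail, with fallbacks**

Step 15. After loss of nitrogen, a 1,2‑hydrogen shift from the allylic CH2 next to the carbene carbon can outrun migration of the pyranyl group, draining the diazo ketone into a conjugated dienone before any ketene forms. The fallback sets out from 9 and comes back at 32. It runs the benzannulation on the parent diazomethyl ketone, which has no such hydrogen, and adds the prenyl group afterwards. Lithiated 9 is acylated with N‑methoxy‑N‑methylacetamide to give 1‑[(2S,3R,4R)‑2,3‑dimethyl‑4‑(triisopropylsilyloxy)‑3,4‑dihydro‑2H‑pyran‑6‑yl]ethan‑1‑one F1. Detrifluoroacetylative diazo transfer as in step 8 gives 2‑diazo‑1‑[(2S,3R,4R)‑2,3‑dimethyl‑4‑(triisopropylsilyloxy)‑3,4‑dihydro‑2H‑pyran‑6‑yl]ethan‑1‑one F2. Irradiation of F2 with 29 and heating should give (2S,3R,4R)‑2,3‑dimethyl‑6‑[(3R)‑1‑(triisopropylsilyloxy)octan‑3‑yl]‑4,7‑bis(triisopropylsilyloxy)chroman‑5‑ol F3. N‑Bromosuccinimide at low temperature brominates the only free ring position, para to the 5‑hydroxyl, to give (2S,3R,4R)‑8‑bromo‑2,3‑dimethyl‑6‑[(3R)‑1‑(triisopropylsilyloxy)octan‑3‑yl]‑4,7‑bis(triisopropylsilyloxy)chroman‑5‑ol F4. Stille coupling of F4 with tributyl(3‑methylbut‑2‑enyl)stannane under Pd(PPh3)4 (zerovalent palladium) in DMF then gives 32.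

Step 3. With the small, volatile aldehyde the catalyst may give insufficient facial or endo selectivity, or the cis C3 centre may epimerise during the acid treatment, so that the pyranone is obtained with low enantiomeric or cis purity. The fallback sets out from 5 and comes back at 7, replacing the cycloaddition by an auxiliary‑controlled aldol route. Boron‑mediated Evans syn‑aldol reaction (Bu2BOTf, i‑Pr2NEt) of commercial (R)‑4‑benzyl‑3‑propionyloxazolidin‑2‑one with 5 gives (R)‑4‑benzyl‑3‑[(2R,3S)‑3‑hydroxy‑2‑methylbutanoyl]oxazolidin‑2‑one F5. Me3Al‑promoted aminolysis with N,O‑dimethylhydroxylamine hydrochloride gives (2R,3S)‑3‑hydroxy‑N‑methoxy‑N,2‑dimethylbutanamide F6. Excess ethynylmagnesium bromide gives (4R,5S)‑5‑hydroxy‑4‑methylhex‑1‑yn‑3‑one F7. Gold‑catalysed 6‑endo‑dig cyclisation of the hydroxyl onto the ynone (Ph3PAuCl, AgOTf, CH2Cl2) then closes the dihydropyranone 7.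

Step 17. The free, electron‑rich diphenol may be oxidised further (quinone‑methide or quinone formation), or the 2,4,6‑trioxygenated benzylic alcohol may ionise and eliminate before it is oxidised. The fallback sets out from 33 and comes back at 37. It masks both phenols before any oxidation and differentiates them at the end by chelation‑controlled demethylation instead of chelation‑controlled methylation. Crude 33 is treated with MeI and K2CO3 in acetone to give (2S,3S,4R)‑6‑[(3R)‑1‑hydroxyoctan‑3‑yl]‑5,7‑dimethoxy‑2,3‑dimethyl‑8‑(3‑methylbut‑2‑enyl)chroman‑4‑ol F8. Dess–Martin periodinane oxidises both alcohols to (3R)‑3‑[(2S,3R)‑5,7‑dimethoxy‑2,3‑dimethyl‑8‑(3‑methylbut‑2‑enyl)‑4‑oxochroman‑6‑yl]octanal F9. Pinnick oxidation gives (3R)‑3‑[(2S,3R)‑5,7‑dimethoxy‑2,3‑dimethyl‑8‑(3‑methylbut‑2‑enyl)‑4‑oxochroman‑6‑yl]octanoic acid F10. BCl3 in CH2Cl2 at −78 °C then cleaves only the 5‑methyl ether that chelates to the C4 carbonyl, giving 37.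

**Further compounds**

F1 | step 15 | 1‑[(2S,3R,4R)‑2,3‑dimethyl‑4‑(triisopropylsilyloxy)‑3,4‑dihydro‑2H‑pyran‑6‑yl]ethan‑1‑one | O1[C@@H](C)[C@@H](C)[C@@H](O[Si](C(C)C)(C(C)C)C(C)C)C=C1C(C)=O
F2 | step 15 | 2‑diazo‑1‑[(2S,3R,4R)‑2,3‑dimethyl‑4‑(triisopropylsilyloxy)‑3,4‑dihydro‑2H‑pyran‑6‑yl]ethan‑1‑one | O1[C@@H](C)[C@@H](C)[C@@H](O[Si](C(C)C)(C(C)C)C(C)C)C=C1C(=O)C=[N+]=[N-]
F3 | step 15 | (2S,3R,4R)‑2,3‑dimethyl‑6‑[(3R)‑1‑(triisopropylsilyloxy)octan‑3‑yl]‑4,7‑bis(triisopropylsilyloxy)chroman‑5‑ol | CCCCC[C@H](CCO[Si](C(C)C)(C(C)C)C(C)C)c1c(O)c2c(cc1O[Si](C(C)C)(C(C)C)C(C)C)O[C@@H](C)[C@@H](C)[C@H]2O[Si](C(C)C)(C(C)C)C(C)C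
F4 | step 15 | (2S,3R,4R)‑8‑bromo‑2,3‑dimethyl‑6‑[(3R)‑1‑(triisopropylsilyloxy)octan‑3‑yl]‑4,7‑bis(triisopropylsilyloxy)chroman‑5‑ol | CCCCC[C@H](CCO[Si](C(C)C)(C(C)C)C(C)C)c1c(O)c2c(c(Br)c1O[Si](C(C)C)(C(C)C)C(C)C)O[C@@H](C)[C@@H](C)[C@H]2O[Si](C(C)C)(C(C)C)C(C)C
F5 | step 3 | (R)‑4‑benzyl‑3‑[(2R,3S)‑3‑hydroxy‑2‑methylbutanoyl]oxazolidin‑2‑one | C[C@H](O)[C@@H](C)C(=O)N1[C@H](Cc2ccccc2)COC1=O
F6 | step 3 | (2R,3S)‑3‑hydroxy‑N‑methoxy‑N,2‑dimethylbutanamide | C[C@H](O)[C@@H](C)C(=O)N(C)OC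
F7 | step 3 | (4R,5S)‑5‑hydroxy‑4‑methylhex‑1‑yn‑3‑one | C[C@H](O)[C@@H](C)C(=O)C#C
F8 | step 17 | (2S,3S,4R)‑6‑[(3R)‑1‑hydroxyoctan‑3‑yl]‑5,7‑dimethoxy‑2,3‑dimethyl‑8‑(3‑methylbut‑2‑enyl)chroman‑4‑ol | CCCCC[C@H](CCO)c1c(OC)c2c(c(CC=C(C)C)c1OC)O[C@@H](C)[C@@H](C)[C@H]2O
F9 | step 17 | (3R)‑3‑[(2S,3R)‑5,7‑dimethoxy‑2,3‑dimethyl‑8‑(3‑methylbut‑2‑enyl)‑4‑oxochroman‑6‑yl]octanal | CCCCC[C@H](CC=O)c1c(OC)c2c(c(CC=C(C)C)c1OC)O[C@@H](C)[C@@H](C)C2=O
F10 | step 17 | (3R)‑3‑[(2S,3R)‑5,7‑dimethoxy‑2,3‑dimethyl‑8‑(3‑methylbut‑2‑enyl)‑4‑oxochroman‑6‑yl]octanoic acid | CCCCC[C@H](CC(=O)O)c1c(OC)c2c(c(CC=C(C)C)c1OC)O[C@@H](C)[C@@H](C)C2=O
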